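**Retrosynthetic overview**
1. Target ⇒ 6β‑alcohol ⇒ 6‑ketone 11. Acetylation comes last, and the C6 stereocentre comes from hydride attack on the α‑face.
2. Ring B is opened at C9–C10 and C8–C9. This is a formal [5+1] union of β‑damascone (ring A plus C6–C8 and C17) with the C9H2 group of spiro ether‑lactone 8, made by two C–H abstraction/radical conjugate additions.
3. Both spiro rings of 8 (oxolane and γ‑lactone, with C13 and C15) come from one enantioselective oxypalladation/CO insertion/lactonisation of the achiral ene‑diol 4.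
4. Diol 4 ⇒ dilithiated methallyl alcohol + ethylene oxide.
5. Ring order: ring A is bought; the oxolane and lactone form together in step 2; ring B forms last in step 4.

Assumption: positions follow labdane numbering (C6 carries the acetate, C9 and C13 are the spiro centres), and the enantiomer of the BOXAX ligand in step 2 is taken to be the one that gives (S)‑8.

**Step 1**
Reactants: 1 2‑methylprop‑2‑en‑1‑ol (methallyl alcohol); 2 oxirane (ethylene oxide)
Product: 4 2‑methylidenepentane‑1,5‑diol, via dilithiated methallyl alcohol 3 (not isolated)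
Conditions: n‑BuLi (2.2 equiv), TMEDA, Et2O/hexane, 0 °C to rt; then 2, −78 °C to rt; H2O
Reagents that add atoms: ethylene oxide (2), C1CO1
Why: Double deprotonation (O–H, then the allylic CH3) gives a symmetrical 2‑(oxidomethyl)allyllithium whose carbon terminus opens the epoxide by SN2 (dianion alkylation); no stereocentre is formed.

**Step 2 (key step)**
Reactants: 4 2‑methylidenepentane‑1,5‑diol; 5 carbon monoxide
Product: 8 (S)‑1,7‑dioxaspiro[4.4]nonan‑8‑one, via alkylpalladium trifluoroacetate 6 (not isolated), via acylpalladium trifluoroacetate 7 (not isolated)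
Conditions: Pd(OCOCF3)2 (5 mol %), iPr‑BOXAX (20 mol %; axis and oxazolines of like configuration, used as whichever enantiomer delivers (S)‑8), p‑benzoquinone (2 equiv), CO (1 atm), CH2Cl2, rt
Reagents that add atoms: carbon monoxide (5), [C-]#[O+]
Why: Proposed new method: the divalent‑palladium–BOXAX complex binds one face of the 1,1‑disubstituted alkene, the C9 hydroxyl adds 5‑exo (oxypalladation) to give σ‑alkylpalladium 6, which has no β‑hydrogen, CO inserts to give 7, and the neighbouring CH2OH captures the acyl group as the γ‑lactone, so both spiro rings, C15 and the C13 stereocentre (S, by ligand‑controlled face selection) arise in one operation while benzoquinone returns zerovalent palladium to the divalent state; the closest known reaction types are the enantioselective domino Wacker/carbonylation of alkenyl phenols at 1,1‑disubstituted alkenes and the hydroxycyclisation–carbonylation–lactonisation of ene‑diols.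

**Step 3**
Reactants: 8 (S)‑1,7‑dioxaspiro[4.4]nonan‑8‑one; 9 β‑damascone, (E)‑1‑(2,6,6‑trimethylcyclohex‑1‑en‑1‑yl)but‑2‑en‑1‑one
Product: 10 (5S)‑2‑[4‑oxo‑4‑(2,6,6‑trimethylcyclohex‑1‑en‑1‑yl)butan‑2‑yl]‑1,7‑dioxaspiro[4.4]nonan‑8‑one (13S fixed; epimers at C8 and C9)
Conditions: (n‑Bu4N)4[W10O32] (2 mol %), 9 (2 equiv), MeCN (0.5 M), 390 nm LED, rt
Reagents that add atoms: none
Why: In this photocatalytic hydrogen‑atom transfer/Giese radical conjugate addition, excited decatungstate abstracts H only from the ether CH2 (C9; the lactone OCH2 and α‑carbonyl CH2 are polarity‑deactivated) and the nucleophilic α‑oxy radical adds to the unhindered crotonyl β‑carbon C8; C8 and C9 form without control relative to C13, C9 is erased in step 4, and the 8R and 8S series are separated after step 4, each enantiopure because 8 is.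

**Step 4**
Reactants: 10 Giese adduct (C8/C9 epimers)
Product: 11 (5S,8R,9R,10S,13S)‑9,13‑epoxy‑6‑oxolabdan‑16,15‑olide (trans‑decalin, 8α‑Me, 9α‑O, 10β‑Me)
Conditions: (n‑Bu4N)4[W10O32] (5 mol %), MeCN (0.01 M), 390 nm LED, rt; SiO2 chromatography (removes the 8S‑derived diastereomers)
Reagents that add atoms: none
Why: Proposed new method: decatungstate abstracts the only hydridic C–H left (the α‑oxy C9–H), the planar nucleophilic C9 radical adds 6‑endo to the enone β‑carbon C10 (Giese cyclisation; 5‑exo attack at the α‑carbon is polarity‑mismatched) through a chair‑like transition state with the C8 methyl equatorial (which avoids a 1,3‑diaxial clash with the C10 methyl, so 8R gives 10S) and the small ring oxygen axial with CH2‑11 equatorial (9R), and hydrogen back‑transfer to the open α‑face of the C5 radical gives the trans ring fusion (5S); the closest known reaction types are decatungstate C–H/Giese alkylations of cyclic ethers and hydrogen‑atom‑transfer‑initiated radical cyclisations that join two fully substituted carbons.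

**Step 5**
Reactants: 11 6‑ketone
Product: 12 (5S,6R,8R,9R,10S,13S)‑9,13‑epoxy‑6β‑hydroxylabdan‑16,15‑olide
Conditions: NaBH4, CeCl3·7H2O, MeOH, −20 to 0 °C
Reagents that add atoms: none
Why: In this Luche‑type borohydride reduction the β‑face of C6 is closed by the two syn‑axial methyls (on C4 and C10), so hydride enters from the α‑face and gives the axial 6β‑alcohol (6R), while the buffered cold medium spares the γ‑lactone and avoids β‑elimination of the C13–O bond.

**Step 6**
Reactants: 12 6β‑alcohol; 13 acetic anhydride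
Product: 14 target
Conditions: Ac2O, DMAP, pyridine, 40 °C
Reagents that add atoms: acetic anhydride (13), CC(=O)OC(C)=O
Why: DMAP‑catalysed acyl transfer esterifies the hindered axial alcohol with retention at C6, and the amine bases are too weak to enolise the β‑alkoxy lactone, so no stereocentre is touched.

**Compound list**
1 | 2‑methylprop‑2‑en‑1‑ol | CC(=C)CO | starting material
2 | oxirane | C1CO1 | starting material
3 | dilithiated methallyl alcohol | [Li]CC(=C)CO[Li] | intermediate
4 | 2‑methylidenepentane‑1,5‑diol | OCCCC(=C)CO | intermediate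
5 | carbon monoxide | [C-]#[O+] | starting material
6 | alkylpalladium trifluoroacetate (oxolane closed, CH2–Pd; BOXAX ligand omitted) | C1CC[C@](C[Pd]OC(=O)C(F)(F)F)(CO)O1 | intermediate
7 | acylpalladium trifluoroacetate (after CO insertion; BOXAX ligand omitted) | C1CC[C@](CC(=O)[Pd]OC(=O)C(F)(F)F)(CO)O1 | intermediate
8 | (S)‑1,7‑dioxaspiro[4.4]nonan‑8‑one | C1CC[C@]2(COC(=O)C2)O1 | intermediate
9 | β‑damascone | C/C=C/C(=O)C1=C(C)CCCC1(C)C | starting material
10 | Giese adduct, 13S, epimers at C8 and C9 | CC(CC(=O)C1=C(C)CCCC1(C)C)C1CC[C@]2(COC(=O)C2)O1 | intermediate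
11 | (5S,8R,9R,10S,13S)‑9,13‑epoxy‑6‑oxolabdan‑16,15‑olide | O=C1C[C@@H](C)[C@]2(CC[C@]3(COC(=O)C3)O2)[C@@]2(C)CCCC(C)(C)[C@H]12 | intermediate
12 | (5S,6R,8R,9R,10S,13S)‑9,13‑epoxy‑6β‑hydroxylabdan‑16,15‑olide | O[C@@H]1C[C@@H](C)[C@]2(CC[C@]3(COC(=O)C3)O2)[C@@]2(C)CCCC(C)(C)[C@H]12 | intermediate
13 | acetic anhydride | CC(=O)OC(C)=O | starting material
14 | target | CC(=O)O[C@@H]1C[C@@H](C)[C@]2(CC[C@]3(COC(=O)C3)O2)[C@@]2(C)CCCC(C)(C)[C@H]12 | target

Total step count: 6. Longest linear sequence: 6 steps (1 → 14; 9 enters at step 3).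

**Steps most likely to fail**

Step 2 may give low ee or stall with an aliphatic alcohol as the nucleophile. The fallback closes the two rings one after the other. It sets out from 4. A catalytic asymmetric iodoetherification (N‑iodosuccinimide, (DHQD)2PHAL or (DHQ)2PHAL as chosen for the required face, −40 °C) gives [(2R)‑2‑(iodomethyl)oxolan‑2‑yl]methanol F1. A light‑driven atom‑transfer carbonylation of this neopentyl iodide (Pd(PPh3)4, CO, K2CO3, hν), with capture of the acyl group by the CH2OH, comes back to the route at 8.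

Step 3 gives no control at C8, so at most half of the material is useful. Two extra steps cost about as much material as the separation, which is why this stays a fallback. It sets out from 10 and resets C8 with a catalyst. Dehydrogenation with 2‑iodoxybenzoic acid (DMSO, 70 °C; C7 is the only enolisable side of the ketone) gives (E)‑2‑[4‑oxo‑4‑(2,6,6‑trimethylcyclohex‑1‑en‑1‑yl)but‑2‑en‑2‑yl]‑1,7‑dioxaspiro[4.4]nonan‑8‑one F2. An asymmetric copper hydride 1,4‑reduction (Cu(OAc)2, (R)‑DTBM‑SEGPHOS, polymethylhydrosiloxane, t‑BuOH, toluene) then delivers the 8R epimers of the adduct F3. This comes back to the route at 10, now free of the 8S series.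

Step 4 may fail because the hindered C9–H is not abstracted, or because the radical does not close onto the tetrasubstituted enone. The fallback builds ring B before the spiro rings. It sets out from 3 and 9.
- Alkylation of 3 with bromoacetaldehyde diethyl acetal gives 5,5‑diethoxy‑2‑methylidenepentan‑1‑ol F4.
- Aqueous acid frees 4‑(hydroxymethyl)pent‑4‑enal F5.
- A thiazolium‑carbene Stetter reaction with 9 (3‑benzyl‑5‑(2‑hydroxyethyl)‑4‑methylthiazolium chloride, Et3N, EtOH) gives 7‑(hydroxymethyl)‑3‑methyl‑1‑(2,6,6‑trimethylcyclohex‑1‑en‑1‑yl)oct‑7‑ene‑1,4‑dione F6.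
- A SmI2–H2O ketyl–enone cyclisation closes ring B to racemic 9α‑hydroxy‑9‑[3‑(hydroxymethyl)but‑3‑enyl]‑4,4,8α,10β‑tetramethyl‑trans‑decalin‑6‑one F7.
- The carbonylative double cyclisation of step 2, now with the tertiary C9 hydroxyl as nucleophile and the ligand of the appropriate hand, turns the two enantiomers of F7 into separable 13S diastereomers and comes back to the route at 11.

**Further compounds**
F1 | step 2 | [(2R)‑2‑(iodomethyl)oxolan‑2‑yl]methanol | C1CC[C@](CI)(CO)O1
F2 | step 3 | (E)‑2‑[4‑oxo‑4‑(2,6,6‑trimethylcyclohex‑1‑en‑1‑yl)but‑2‑en‑2‑yl]‑1,7‑dioxaspiro[4.4]nonan‑8‑one (13S, C9 epimers) | C/C(=C\C(=O)C1=C(C)CCCC1(C)C)C1CC[C@]2(COC(=O)C2)O1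
F3 | step 3 | 8R epimers of adduct 10 (13S, C9 epimers) | O=C(C[C@@H](C)C1CC[C@]2(COC(=O)C2)O1)C1=C(C)CCCC1(C)C
F4 | step 4 | 5,5‑diethoxy‑2‑methylidenepentan‑1‑ol | OCC(=C)CCC(OCC)OCC
F5 | step 4 | 4‑(hydroxymethyl)pent‑4‑enal | O=CCCC(=C)CO
F6 | step 4 | 7‑(hydroxymethyl)‑3‑methyl‑1‑(2,6,6‑trimethylcyclohex‑1‑en‑1‑yl)oct‑7‑ene‑1,4‑dione (racemic) | CC(CC(=O)C1=C(C)CCCC1(C)C)C(=O)CCC(=C)CO
F7 | step 4 | 9α‑hydroxy‑9‑[3‑(hydroxymethyl)but‑3‑enyl]‑4,4,8α,10β‑tetramethyl‑trans‑decalin‑6‑one (racemic, natural enantiomer drawn) | O=C1C[C@@H](C)[C@](O)(CCC(=C)CO)[C@@]2(C)CCCC(C)(C)[C@H]12
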